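**Retrosynthetic overview**
1. Feature: in ring A, carbon C1 carries the ether oxygen to ring B and lies between the hydroxylated carbons C2 and C6, and C4 is hydroxylated too. C2–C1–C6 is therefore an O-aryl malonyl unit and C3–C4–C5 an acetone unit, so ring A can be grown around an ether bond that already exists.
2. Last operations: thirteen-fold O-demethylation, preceded by an Ullmann coupling of an A–B phenol (free OH on C2 of ring B) with a C–D–E aryl iodide. This coupling makes the ether between C2 of ring B and C1 of ring C.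
3. A–B half: ring A is opened at C2–C3 and C5–C6 (double Claisen, aryloxymalonate plus dimethyl 3-oxopentanedioate). Its C1–O bond comes from SN2 on bromomalonate. Ring B comes from 2-hydroxy-4,6-dimethoxybenzaldehyde, whose CHO becomes the C2 oxygen by Baeyer–Villiger oxidation.
4. C–D–E half: two Ullmann couplings are built around 6-bromo-2,3,4-trimethoxybenzaldehyde, whose CHO becomes the C2 oxygen of ring D. The iodide at C1 of ring C comes from sterically controlled C–H borylation and iododeboronation.
5. Ring order: rings B, C, D and E are bought as benzenes; ring A is the only ring formed (step 6).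

Key step: step 6

Remark: the target has no stereocentre. Cn(X) means carbon n of ring X. C1(A) bears O to ring B. C1(B) bears O to ring A and C2(B) bears O to ring C. C1(C) bears O to ring B and C4(C) bears O to ring D. C1(D) bears O to ring C and C2(D) bears O to ring E. C1(E) bears O to ring D.

**Step 1**
Reactants: 1 2-hydroxy-4,6-dimethoxybenzaldehyde
Product: 2 2,4-dimethoxy-6-(methoxymethoxy)benzaldehyde
Conditions: NaH, MOMCl, DMF, 0 °C to rt
Reagents that add atoms: chloromethyl methyl ether, COCCl
Why: Williamson-type O-alkylation of the sodium phenoxide by the very reactive chloromethyl ether overcomes the OH···O=C hydrogen bond, and an acetal is preferred to a silyl group because a silyl group would migrate between the two adjacent oxygens under the base of step 3 and scramble C1(B) against C2(B).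

**Step 2**
Reactants: 2 2,4-dimethoxy-6-(methoxymethoxy)benzaldehyde
Product: 4 2,4-dimethoxy-6-(methoxymethoxy)phenol, via aryl formate 3 (not isolated)
Conditions: mCPBA, CH2Cl2, 0 °C to rt; then K2CO3 (cat.), MeOH, rt, argon
Reagents that add atoms: mCPBA, OOC(=O)c1cccc(Cl)c1
Why: In this Baeyer–Villiger oxidation the aryl group, enriched by two ortho oxygens and one para oxygen, migrates in preference to hydride, and the formate 3 is then transesterified by methanol without touching the acetal.

**Step 3**
Reactants: 4 2,4-dimethoxy-6-(methoxymethoxy)phenol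
Product: 5 2-(benzyloxy)-1,5-dimethoxy-3-(methoxymethoxy)benzene
Conditions: BnBr, K2CO3, DMF, rt, argon
Reagents that add atoms: benzyl bromide, BrCc1ccccc1
Why: Williamson ether synthesis on the only free hydroxyl, with no group next to it that can migrate, fixes benzyl on the oxygen of C2(B).

**Step 4**
Reactants: 5 2-(benzyloxy)-1,5-dimethoxy-3-(methoxymethoxy)benzene
Product: 6 2-(benzyloxy)-3,5-dimethoxyphenol
Conditions: HCl (cat.), MeOH, 50 °C
Reagents that add atoms: none
Why: Acid-catalysed acetal exchange with methanol removes the methoxymethyl group, while benzyl and methyl aryl ethers are inert to dilute acid.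

**Step 5**
Reactants: 6 2-(benzyloxy)-3,5-dimethoxyphenol; 7 dimethyl bromomalonate
Product: 8 dimethyl 2-[2-(benzyloxy)-3,5-dimethoxyphenoxy]propanedioate
Conditions: K2CO3, acetone, rt to 50 °C
Reagents that add atoms: none
Why: Williamson ether synthesis (SN2 of a phenoxide on the doubly activated halomalonate, routine for phenols) lays down the C1(A)–O–C1(B) ether before ring A exists and so spares any coupling at a carbon flanked by two oxygens.

**Step 6**
Reactants: 8 dimethyl 2-[2-(benzyloxy)-3,5-dimethoxyphenoxy]propanedioate; 9 dimethyl 3-oxopentanedioate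
Product: 11 dimethyl 5-[2-(benzyloxy)-3,5-dimethoxyphenoxy]-2,4,6-trihydroxybenzene-1,3-dicarboxylate, via open-chain triester 10 (not isolated)
Conditions: NaOMe (3.5 equiv), toluene–MeOH, reflux, 9 (1.5 equiv) added over 2 h, MeOH–toluene azeotrope distilled off; then 1 M HCl
Reagents that add atoms: none
Why: Proposed new method: the sodium enolate of 9 should attack one ester carbonyl of 8 (intermolecular Claisen condensation, bond C2–C3 of ring A) to give the open-chain triester 10, whose second β-keto ester enolate then acylates at carbon with the remaining malonyl ester in a Dieckmann-type 6-exo-trig closure (bond C5–C6) that completes ring A. The cyclohexane-1,3,5-trione so formed still has its C1–H, enolises to the benzene ring and is held as a sodium phenoxide, which together with removal of methanol pulls every preceding equilibrium forward. The closest known reactions are the alkoxide-mediated condensation of malonic esters with acetonedicarboxylates to phloroglucinol carboxylates and, on the electrophile side, the NaOMe-mediated double acylation of amidines by 2-aryloxymalonates to 5-aryloxypyrimidine-4,6-diols; a 2-aryloxymalonate has not been shown to take up a carbon 1,3-dinucleophile. Acylation at carbon instead of oxygen is needed and is secured by reversibility, since a 2-pyranone from O-acylation remains an ester that methoxide cleaves again whereas the phenoxide of 11 does not revert. Cross-condensation must also beat the aldol-type self-condensation of 9, which is why 9 is fed slowly into hot base so that its ketone is always masked as enolate and 8 is always in local excess; the resting of 8 as its own unreactive enolate is the chief danger. Both partners have a mirror plane through C1 and C4 of the ring to be formed, so no regiochemical question and no stereocentre arises.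

**Step 7**
Reactants: 11 dimethyl 5-[2-(benzyloxy)-3,5-dimethoxyphenoxy]-2,4,6-trihydroxybenzene-1,3-dicarboxylate
Product: 13 2-[2-(benzyloxy)-3,5-dimethoxyphenoxy]benzene-1,3,5-triol, via isophthalic diacid 12 (not isolated)
Conditions: KOH, degassed H2O–MeOH, reflux, argon; then 2 M HCl to pH 2, 80 °C
Reagents that add atoms: none
Why: Saponification is followed by protodecarboxylation, because 2,4,6-trihydroxybenzoic acids lose CO2 readily on warming in acid through ipso-protonation of the phloroglucinol ring, and benzyl, methyl and diaryl ethers survive both media when air is excluded.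

**Step 8**
Reactants: 13 2-[2-(benzyloxy)-3,5-dimethoxyphenoxy]benzene-1,3,5-triol
Product: 14 2-(benzyloxy)-1,5-dimethoxy-3-(2,4,6-trimethoxyphenoxy)benzene
Conditions: Me2SO4, K2CO3, acetone, reflux
Reagents that add atoms: dimethyl sulfate, COS(=O)(=O)OC
Why: Williamson O-methylation with the hard electrophile Me2SO4 and a weak base in acetone is the standard route to phloroglucinol trimethyl ethers and favours O- over C-alkylation.

**Step 9**
Reactants: 14 2-(benzyloxy)-1,5-dimethoxy-3-(2,4,6-trimethoxyphenoxy)benzene
Product: 15 2,4-dimethoxy-6-(2,4,6-trimethoxyphenoxy)phenol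
Conditions: H2 (1 atm), Pd/C, EtOAc–MeOH, rt
Reagents that add atoms: none
Why: Catalytic hydrogenolysis cleaves only the benzylic C–O bond and frees the hydroxyl on C2(B), methyl and diaryl ethers being inert.

**Step 10**
Reactants: 16 5-bromo-1,2,3-trimethoxybenzene
Product: 18 6-bromo-2,3,4-trimethoxybenzaldehyde, via aryl(chloro)methyl methyl ether 17 (not isolated)
Conditions: Cl2CHOMe, TiCl4, CH2Cl2, −10 to 0 °C; then ice–1 M HCl
Reagents that add atoms: dichloromethyl methyl ether, COC(Cl)Cl; water, O
Why: In this Rieche formylation (Friedel–Crafts type) the two open positions of 16 are equivalent and each is ortho and para to methoxy groups, so a single aldehyde with Br ortho to CHO should result after hydrolysis of 17.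

**Step 11**
Reactants: 18 6-bromo-2,3,4-trimethoxybenzaldehyde; 19 2,6-dimethoxyphenol
Product: 20 6-(2,6-dimethoxyphenoxy)-2,3,4-trimethoxybenzaldehyde
Conditions: CuI (10 mol %), picolinic acid (20 mol %), K3PO4, DMSO, 90 °C, argon
Reagents that add atoms: none
Why: In this ligand-accelerated Ullmann diaryl ether synthesis the bromide has a single ortho substituent, a formyl group that activates it, and the CuI–picolinic acid system is known to accept 2,6-disubstituted phenols, so the C4(C)–O–C1(D) bond forms with the crowding on the nucleophile only.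

**Step 12**
Reactants: 20 6-(2,6-dimethoxyphenoxy)-2,3,4-trimethoxybenzaldehyde
Product: 22 6-(2,6-dimethoxyphenoxy)-2,3,4-trimethoxyphenol, via aryl formate 21 (not isolated)
Conditions: mCPBA, CH2Cl2, 0 °C to rt; then K2CO3 (cat.), MeOH, rt, argon
Reagents that add atoms: mCPBA, OOC(=O)c1cccc(Cl)c1
Why: In this Baeyer–Villiger oxidation the formyl carbon sits between two oxygenated carbons and para to a third, so aryl migration is strongly favoured, and methanolysis of 21 then sets the hydroxyl on C2(D).

**Step 13**
Reactants: 22 6-(2,6-dimethoxyphenoxy)-2,3,4-trimethoxyphenol; 23 5-iodo-1,2,3-trimethoxybenzene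
Product: 24 1-(2,6-dimethoxyphenoxy)-3,4,5-trimethoxy-2-(3,4,5-trimethoxyphenoxy)benzene
Conditions: CuI (15 mol %), picolinic acid (30 mol %), K3PO4, DMSO, 100 °C, argon
Reagents that add atoms: none
Why: This Ullmann diaryl ether synthesis joins a 2,6-disubstituted phenol to an aryl iodide with two free ortho positions, the pairing for which CuI–picolinic acid is established, and argon protects the easily oxidised phenoxide of 22.

**Step 14**
Reactants: 24 1-(2,6-dimethoxyphenoxy)-3,4,5-trimethoxy-2-(3,4,5-trimethoxyphenoxy)benzene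
Product: 25 2-{3,5-dimethoxy-4-[3,4,5-trimethoxy-2-(3,4,5-trimethoxyphenoxy)phenoxy]phenyl}-4,4,5,5-tetramethyl-1,3,2-dioxaborolane
Conditions: [Ir(OMe)(cod)]2 (1.5 mol %), dtbpy (3 mol %), B2pin2 (1.0 equiv), THF, 80 °C
Reagents that add atoms: bis(pinacolato)diboron, CC1(C)OB(OC1(C)C)B1OC(C)(C)C(C)(C)O1
Why: Iridium-catalysed C–H borylation is ruled by sterics, and C1(C)–H is the only C–H of 24 without an ortho substituent (C2/C6 of ring C, C6 of ring D and C2/C6 of ring E all lie next to oxygen substituents), as in the known 5-borylation of 1,2,3-trisubstituted benzenes.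

**Step 15**
Reactants: 25 the pinacol boronate of step 14
Product: 26 1-(4-iodo-2,6-dimethoxyphenoxy)-3,4,5-trimethoxy-2-(3,4,5-trimethoxyphenoxy)benzene
Conditions: CuI (10 mol %), 1,10-phenanthroline (20 mol %), KI, MeOH–H2O, air, 80 °C
Reagents that add atoms: potassium iodide, [K+].[I-]
Why: Copper-catalysed aerobic iododeboronation of aryl pinacol boronates places iodide on the boron-bearing carbon through transmetalation, so no strong electrophilic iodine source meets the electron-rich rings D and E.

**Step 16**
Reactants: 15 2,4-dimethoxy-6-(2,4,6-trimethoxyphenoxy)phenol; 26 1-(4-iodo-2,6-dimethoxyphenoxy)-3,4,5-trimethoxy-2-(3,4,5-trimethoxyphenoxy)benzene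
Product: 27 1-{4-[2,4-dimethoxy-6-(2,4,6-trimethoxyphenoxy)phenoxy]-2,6-dimethoxyphenoxy}-3,4,5-trimethoxy-2-(3,4,5-trimethoxyphenoxy)benzene (tridecamethyl ether of the target)
Conditions: CuI (20 mol %), picolinic acid (40 mol %), K3PO4, DMSO, 105 °C, argon
Reagents that add atoms: none
Why: In this Ullmann diaryl ether synthesis the iodide at C1(C) has hydrogen on both sides, so all the crowding lies on the phenoxide of 15, the case this catalyst system tolerates, and the non-oxidising medium suits a phenol that is a hydroquinone monoether.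

**Step 17**
Reactants: 27 tridecamethyl ether
Product: 28 5-{4-[2,4-dihydroxy-6-(2,4,6-trihydroxyphenoxy)phenoxy]-2,6-dihydroxyphenoxy}-4-(3,4,5-trihydroxyphenoxy)benzene-1,2,3-triol (target)
Conditions: BBr3 (excess), CH2Cl2, −78 °C to rt, argon; then MeOH–H2O, 0 °C; degassed reversed-phase purification
Reagents that add atoms: none
Why: In this Lewis acid-mediated aryl methyl ether cleavage BBr3 binds each methoxy oxygen and bromide removes the methyl group by SN2, a path closed to the C(sp2)–O bonds of the four diaryl ethers, and hydrolysis of the aryl borates should free all thirteen hydroxyls.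

**Compound list**
1 | 2-hydroxy-4,6-dimethoxybenzaldehyde | COc1cc(O)c(C=O)c(OC)c1 | starting material
2 | 2,4-dimethoxy-6-(methoxymethoxy)benzaldehyde | COCOc1cc(OC)cc(OC)c1C=O | intermediate
3 | 2,4-dimethoxy-6-(methoxymethoxy)phenyl formate | COCOc1cc(OC)cc(OC)c1OC=O | intermediate
4 | 2,4-dimethoxy-6-(methoxymethoxy)phenol | COCOc1cc(OC)cc(OC)c1O | intermediate
5 | 2-(benzyloxy)-1,5-dimethoxy-3-(methoxymethoxy)benzene | COCOc1cc(OC)cc(OC)c1OCc1ccccc1 | intermediate
6 | 2-(benzyloxy)-3,5-dimethoxyphenol | COc1cc(O)c(OCc2ccccc2)c(OC)c1 | intermediate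
7 | dimethyl bromomalonate | COC(=O)C(Br)C(=O)OC | starting material
8 | dimethyl 2-[2-(benzyloxy)-3,5-dimethoxyphenoxy]propanedioate | COC(=O)C(Oc1cc(OC)cc(OC)c1OCc1ccccc1)C(=O)OC | intermediate
9 | dimethyl 3-oxopentanedioate | COC(=O)CC(=O)CC(=O)OC | starting material
10 | dimethyl 2-[2-(benzyloxy)-3,5-dimethoxyphenoxy]-4-(methoxycarbonyl)-3,5-dioxoheptanedioate | COC(=O)CC(=O)C(C(=O)OC)C(=O)C(Oc1cc(OC)cc(OC)c1OCc1ccccc1)C(=O)OC | intermediate
11 | dimethyl 5-[2-(benzyloxy)-3,5-dimethoxyphenoxy]-2,4,6-trihydroxybenzene-1,3-dicarboxylate | COC(=O)c1c(O)c(Oc2cc(OC)cc(OC)c2OCc2ccccc2)c(O)c(C(=O)OC)c1O | intermediate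
12 | 5-[2-(benzyloxy)-3,5-dimethoxyphenoxy]-2,4,6-trihydroxybenzene-1,3-dicarboxylic acid | OC(=O)c1c(O)c(Oc2cc(OC)cc(OC)c2OCc2ccccc2)c(O)c(C(=O)O)c1O | intermediate
13 | 2-[2-(benzyloxy)-3,5-dimethoxyphenoxy]benzene-1,3,5-triol | Oc1cc(O)c(Oc2cc(OC)cc(OC)c2OCc2ccccc2)c(O)c1 | intermediate
14 | 2-(benzyloxy)-1,5-dimethoxy-3-(2,4,6-trimethoxyphenoxy)benzene | COc1cc(OC)c(Oc2cc(OC)cc(OC)c2OCc2ccccc2)c(OC)c1 | intermediate
15 | 2,4-dimethoxy-6-(2,4,6-trimethoxyphenoxy)phenol | COc1cc(OC)c(Oc2cc(OC)cc(OC)c2O)c(OC)c1 | intermediate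
16 | 5-bromo-1,2,3-trimethoxybenzene | COc1cc(Br)cc(OC)c1OC | starting material
17 | 1-bromo-2-[chloro(methoxy)methyl]-3,4,5-trimethoxybenzene | COC(Cl)c1c(Br)cc(OC)c(OC)c1OC | intermediate
18 | 6-bromo-2,3,4-trimethoxybenzaldehyde | COc1cc(Br)c(C=O)c(OC)c1OC | intermediate
19 | 2,6-dimethoxyphenol | COc1cccc(OC)c1O | starting material
20 | 6-(2,6-dimethoxyphenoxy)-2,3,4-trimethoxybenzaldehyde | COc1cccc(OC)c1Oc1cc(OC)c(OC)c(OC)c1C=O | intermediate
21 | 6-(2,6-dimethoxyphenoxy)-2,3,4-trimethoxyphenyl formate | COc1cccc(OC)c1Oc1cc(OC)c(OC)c(OC)c1OC=O | intermediate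
22 | 6-(2,6-dimethoxyphenoxy)-2,3,4-trimethoxyphenol | COc1cccc(OC)c1Oc1cc(OC)c(OC)c(OC)c1O | intermediate
23 | 5-iodo-1,2,3-trimethoxybenzene | COc1cc(I)cc(OC)c1OC | starting material
24 | 1-(2,6-dimethoxyphenoxy)-3,4,5-trimethoxy-2-(3,4,5-trimethoxyphenoxy)benzene | COc1cccc(OC)c1Oc1cc(OC)c(OC)c(OC)c1Oc1cc(OC)c(OC)c(OC)c1 | intermediate
25 | 2-{3,5-dimethoxy-4-[3,4,5-trimethoxy-2-(3,4,5-trimethoxyphenoxy)phenoxy]phenyl}-4,4,5,5-tetramethyl-1,3,2-dioxaborolane | COc1cc(B2OC(C)(C)C(C)(C)O2)cc(OC)c1Oc1cc(OC)c(OC)c(OC)c1Oc1cc(OC)c(OC)c(OC)c1 | intermediate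
26 | 1-(4-iodo-2,6-dimethoxyphenoxy)-3,4,5-trimethoxy-2-(3,4,5-trimethoxyphenoxy)benzene | COc1cc(I)cc(OC)c1Oc1cc(OC)c(OC)c(OC)c1Oc1cc(OC)c(OC)c(OC)c1 | intermediate
27 | 1-{4-[2,4-dimethoxy-6-(2,4,6-trimethoxyphenoxy)phenoxy]-2,6-dimethoxyphenoxy}-3,4,5-trimethoxy-2-(3,4,5-trimethoxyphenoxy)benzene | COc1cc(OC)c(Oc2cc(OC)cc(OC)c2Oc2cc(OC)c(Oc3cc(OC)c(OC)c(OC)c3Oc3cc(OC)c(OC)c(OC)c3)c(OC)c2)c(OC)c1 | intermediate
28 | 5-{4-[2,4-dihydroxy-6-(2,4,6-trihydroxyphenoxy)phenoxy]-2,6-dihydroxyphenoxy}-4-(3,4,5-trihydroxyphenoxy)benzene-1,2,3-triol | Oc1cc(O)c(Oc2cc(O)cc(O)c2Oc2cc(O)c(Oc3cc(O)c(O)c(O)c3Oc3cc(O)c(O)c(O)c3)c(O)c2)c(O)c1 | target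

**Step counts**
- Total step count: 17.
- Longest linear sequence: 11 steps (steps 1–9, 16 and 17).
- The C–D–E branch (steps 10–15) is made in parallel.

**Steps most likely to fail**

Step 6.
- What may go wrong: 8 may rest as its own enolate and lose its electrophilicity. Meanwhile 9 may self-condense in an aldol–Claisen manner, or the sequence may stall after O-acylation.
- Fallback: it uses known chemistry and gives up the ring construction in favour of an arylation. It sets out from 6 and comes back at 14.
- Phenol 6 is heated with 4-fluoro-3,5-dimethoxybenzaldehyde and Cs2CO3 in DMSO (nucleophilic aromatic substitution para to the formyl group). This gives 4-[2-(benzyloxy)-3,5-dimethoxyphenoxy]-3,5-dimethoxybenzaldehyde F1.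
- Baeyer–Villiger oxidation with mCPBA gives 4-[2-(benzyloxy)-3,5-dimethoxyphenoxy]-3,5-dimethoxyphenyl formate F2.
- K2CO3 in MeOH converts this into 4-[2-(benzyloxy)-3,5-dimethoxyphenoxy]-3,5-dimethoxyphenol F3.
- Me2SO4 and K2CO3 in acetone methylate the new hydroxyl at C4(A) to give 14.

Step 16.
- What may go wrong: C–O bond formation at the doubly ortho-substituted phenoxide of 15 may be slow. Hydrodeiodination of 26 and oxidative loss of 15 could then take over.
- Fallback: it sets out from 25, so it also bypasses step 15, and it comes back at 27.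
- NaIO4 and NH4OAc in acetone–water cleave the pinacol ester to {3,5-dimethoxy-4-[3,4,5-trimethoxy-2-(3,4,5-trimethoxyphenoxy)phenoxy]phenyl}boronic acid F4.
- F4 is joined to 15 by Chan–Lam–Evans coupling (Cu(OAc)2, pyridine, 4 Å molecular sieves, CH2Cl2, rt, dry air).
- This is an oxidative coupling at room temperature through a trivalent copper aryl phenoxide. It is known to accept 2,6-disubstituted phenols and favours electron-rich boronic acids with free ortho positions.

Step 17.
- What may go wrong: partly demethylated aryl borates may precipitate and stop the cleavage short. The pyrogallol-type rings D and E may also autoxidise during work-up and chromatography.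
- Fallback: it sets out from 27 and comes back at 28.
- The crude product of the BBr3 treatment is not purified. It is peracetylated (Ac2O, pyridine, rt) to the tridecaacetate of the target F5.
- F5 is air-stable and can be chromatographed on silica, which separates it from material that still carries methyl groups.
- Acid-catalysed methanolysis (HCl generated from AcCl in MeOH, 40 °C, argon) then releases 28, with only a volatile ester to evaporate.

**Further compounds**
F1 | step 6 | 4-[2-(benzyloxy)-3,5-dimethoxyphenoxy]-3,5-dimethoxybenzaldehyde | COc1cc(C=O)cc(OC)c1Oc1cc(OC)cc(OC)c1OCc1ccccc1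
F2 | step 6 | 4-[2-(benzyloxy)-3,5-dimethoxyphenoxy]-3,5-dimethoxyphenyl formate | COc1cc(OC=O)cc(OC)c1Oc1cc(OC)cc(OC)c1OCc1ccccc1
F3 | step 6 | 4-[2-(benzyloxy)-3,5-dimethoxyphenoxy]-3,5-dimethoxyphenol | COc1cc(O)cc(OC)c1Oc1cc(OC)cc(OC)c1OCc1ccccc1
F4 | step 16 | {3,5-dimethoxy-4-[3,4,5-trimethoxy-2-(3,4,5-trimethoxyphenoxy)phenoxy]phenyl}boronic acid | COc1cc(B(O)O)cc(OC)c1Oc1cc(OC)c(OC)c(OC)c1Oc1cc(OC)c(OC)c(OC)c1
F5 | step 17 | tridecaacetate of the target | CC(=O)Oc1cc(OC(C)=O)c(Oc2cc(OC(C)=O)cc(OC(C)=O)c2Oc2cc(OC(C)=O)c(Oc3cc(OC(C)=O)c(OC(C)=O)c(OC(C)=O)c3Oc3cc(OC(C)=O)c(OC(C)=O)c(OC(C)=O)c3)c(OC(C)=O)c2)c(OC(C)=O)c1
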